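All runs were computed on assumed constants; the scatter is artificial.

As a working balance, each E that reacts in the fast first minutes takes one J with it, so a flask then holds the surplus of whichever was charged in excess. The coming row keeps J and the time and changes E, and the decision is which E charge to keep for Z.

| setting | larch | ash | epsilon | delta | eta | gamma | zeta |
|---|---|---|---|---|---|---|---|
| E | 0.21 M | 0.82 M | 0.20 M | 0.40 M | 0.80 M | 1.5 M | 3.0 M |
| J | 0.408 M | 0.408 M | 0.408 M | 0.408 M | 0.408 M | 0.408 M | 0.408 M |
| remark | run made earlier | run made earlier |  |  |  |  |  |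
| time |  |  | 12 min | 12 min | 12 min | 12 min | 12 min |

| run | time / min | Z / % |
|---|---|---|
| larch | 1.50 | 26.0 |
| larch | 3.00 | 25.4 |
| larch | 5.00 | 25.0 |
| larch | 6.00 | 25.7 |
| larch | 8.00 | 25.9 |
| ash | 0.667 | 8.5 |
| ash | 1.33 | 8.8 |
| ash | 2.50 | 8.6 |
| ash | 4.00 | 7.4 |
| ash | 8.00 | 7.1 |

(standard deviation of a reading: 0.5 percentage points)

- "hardly changes" means that all values lie within two and a half points (for a concentration: within two and a half percent of the largest)

- [Z] at the end for epsilon, delta, eta, gamma, zeta, in this order
- the shape of the row from first to last (falls all the way / falls, then rises / hardly changes / rises, then falls / rises all the way)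

Larch, with E as limiting reagent, stays level, reading 26.0 % at 1.50 min and 25.9 % at 8.00 min. Ash, with J limiting, leaves a surplus of 0.412 M of E, and its Z sinks from a mean of 8.63 % near 1.50 min to 7.25 % near 6.00 min. The reckoning here therefore reads the loss of Z as pseudo-first-order, with free [E] setting its rate. Ash gives 0.0942 M⁻¹ min⁻¹ for the loss constant, the fraction of Z lost per minute per molar of free E.

The early ash mean is 0.0708 M of Z from a spent J charge. Delta has no surplus E, since 0.40 M lies below 0.408 M, so this reckoning expects about that value there. With the surplus as free E, the same start decays to 0.0480 M for eta, 0.0240 M for gamma and 0.00546 M for zeta. Epsilon has E limiting, as larch does, so this reckoning applies the mean larch reading of 25.6 % to its charge and expects 0.0512 M. The charge to keep is therefore delta's, whose reckoned [Z] exceeds those of epsilon, eta, gamma and zeta.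

The forecast gives 0.052 M, 0.07 M, 0.063 M, 0.03 M and 0.012 M, with the shape rises, then falls; in its words, “Z falls roughly as 1/E”. It stands higher than this reckoning at zeta.

The flask gives 0.0526 M, 0.0744 M, 0.0499 M, 0.0243 M and 0.00512 M, with the shape rises, then falls.

    E + J → Z (k = 187 M⁻¹ min⁻¹)
    E + J → D, rate k2*[E] as long as [J] is above zero (k = 160 min⁻¹)
    E + Z → L (k = 0.0877 M⁻¹ min⁻¹)

Eta at 12.0 min holds 45.9 % of its E charge as free E, with J at 0 %. With that free E, the loss constant takes eta's Z from 7.59 % at 6.00 min to 6.17 %. For zeta, with 84.1 % of its E free, it takes Z from 0.645 % at 6.00 min to 0.155 %. Zeta holds 0.171 % at 12.0 min.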